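**Retrosynthetic overview**
- The strategy rests on the quaternary C2 of the cyclohexane (ring A), which lies between the oxygenated C1 and the arm-bearing methine C3. The C2–C3 bond is made by a 1,2-shift that expands an epoxy cyclopentanol (20) to the 2-hydroxymethyl cyclohexanone 21.
- 20 comes from cyclopentanone 11 (cyclopent-2-en-1-one; CBS reduction, B-alkyl Suzuki coupling, anti hydroboration) and a Shapiro-derived 2-lithio-1-alkene, followed by hydroxyl-directed epoxidation.
- After the expansion, the CH2OH group directs the C1 carbinol and is then reduced to the C2 methyl. The C4 ketone and the C3 arm are joined in an eight-membered enoate lactone (tethered olefination), which masks the (Z)-enal.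
- The pent-3-ynyl chain becomes an (E)-vinyl iodide and is coupled (Ni/Cr) with epoxy aldehyde 40. The tetrahydrofuran (ring B) closes by 5-endo opening of the epoxide; lactone reduction and MnO2 oxidation finish the synthesis.
- Ring order: cyclopentane (bought) → ring A (step 13) → temporary lactone (step 22) → ring B (step 28).

Key step: step 13

Assumption: hex-1-en-5-yne, allyloxy(tert-butyl)dimethylsilane and 2-(diethoxyphosphoryl)propanoic acid are taken as purchasable, and in step 27 the antipode of the sulfonamide ligand that gives the 5′R carbinol is the one used.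

Locants: ring A is C1 (carbinol), C2 (quaternary), C3 (arm), C4 (enal carbon), C5, C6. Ring B is O1′, C2′ (quaternary), C3′ (CHOH), C4′, C5′.

**Step 1**
Reactants: 1 cyclopent-2-en-1-one
Product: 2 2-iodocyclopent-2-en-1-one
Conditions: I2, K2CO3, DMAP (cat.), THF/H2O, rt
Reagents that add atoms: iodine, II
Why: Amine-catalysed α-iodination of an enone (conjugate addition of DMAP, iodination of the enolate, elimination), a Baylis–Hillman-type halogenation.

**Step 2**
Reactants: 2 2-iodocyclopent-2-en-1-one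
Product: 3 (S)-2-iodocyclopent-2-en-1-ol
Conditions: (R)-2-methyl-CBS-oxazaborolidine (0.1 equiv), BH3·SMe2, THF, 0 °C
Reagents that add atoms: none
Why: Corey–Bakshi–Shibata reduction in which the iodoalkene side acts as the large group, so the (R)-catalyst should deliver hydride to give the (S)-carbinol.

**Step 3**
Reactants: 3 (S)-2-iodocyclopent-2-en-1-ol
Product: 4 (S)-1-iodo-5-(4-methoxybenzyloxy)cyclopent-1-ene
Conditions: NaH, 4-methoxybenzyl chloride, Bu4NI (cat.), THF/DMF, 0 °C to rt
Reagents that add atoms: 4-methoxybenzyl chloride, COc1ccc(CCl)cc1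
Why: Williamson etherification gives a temporary ether that survives the coupling and hydroboration and is later removed oxidatively in the presence of silyl ethers.

**Step 4**
Reactants: 4 (S)-1-iodo-5-(4-methoxybenzyloxy)cyclopent-1-ene; 5 allyloxy(tert-butyl)dimethylsilane
Product: 7 tert-butyl{3-[(5S)-5-(4-methoxybenzyloxy)cyclopent-1-en-1-yl]propoxy}dimethylsilane, via alkylborane 6 (not isolated)
Conditions: 5, 9-BBN, THF, rt; then 4, PdCl2(dppf) (cat.), AsPh3, Cs2CO3, DMF/H2O, rt
Reagents that add atoms: none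
Why: Anti-Markovnikov hydroboration of the allyl ether followed by B-alkyl Suzuki–Miyaura coupling with the vinyl iodide installs the protected three-carbon arm in one operation.

**Step 5**
Reactants: 7 tert-butyl{3-[(5S)-5-(4-methoxybenzyloxy)cyclopent-1-en-1-yl]propoxy}dimethylsilane
Product: 8 (1S,2R,3S)-2-[3-(tert-butyldimethylsilyloxy)propyl]-3-(4-methoxybenzyloxy)cyclopentan-1-ol
Conditions: BH3·THF, THF, 0 °C to rt; then NaOH, H2O2, 0 °C
Reagents that add atoms: hydrogen peroxide, OO
Why: Hydroboration–oxidation adds H and B syn from the face opposite the allylic ether with boron on the less substituted carbon, so the arm ends cis to the benzyl ether and trans to the new hydroxyl, which sets both ring stereocentres.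

**Step 6**
Reactants: 8 (1S,2R,3S)-2-[3-(tert-butyldimethylsilyloxy)propyl]-3-(4-methoxybenzyloxy)cyclopentan-1-ol
Product: 9 1-{[(1S,2S,3S)-3-(tert-butyldimethylsilyloxy)-2-[3-(tert-butyldimethylsilyloxy)propyl]cyclopentyl]oxymethyl}-4-methoxybenzene
Conditions: t-BuMe2SiCl, imidazole, DMF, rt
Reagents that add atoms: tert-butyldimethylsilyl chloride, CC(C)(C)[Si](C)(C)Cl
Why: Standard silylation of the secondary alcohol that will later become the C4 oxygen of ring A.

**Step 7**
Reactants: 9 the bis-silyl 4-methoxybenzyl ether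
Product: 10 (1S,2S,3S)-3-(tert-butyldimethylsilyloxy)-2-[3-(tert-butyldimethylsilyloxy)propyl]cyclopentan-1-ol
Conditions: DDQ, CH2Cl2/pH 7 buffer, 0 °C
Reagents that add atoms: none
Why: Oxidative cleavage of the 4-methoxybenzyl ether by DDQ leaves both silyl ethers untouched.

**Step 8**
Reactants: 10 (1S,2S,3S)-3-(tert-butyldimethylsilyloxy)-2-[3-(tert-butyldimethylsilyloxy)propyl]cyclopentan-1-ol
Product: 11 (2R,3S)-3-(tert-butyldimethylsilyloxy)-2-[3-(tert-butyldimethylsilyloxy)propyl]cyclopentan-1-one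
Conditions: Dess–Martin periodinane, NaHCO3, CH2Cl2, rt
Reagents that add atoms: none
Why: Buffered Dess–Martin oxidation gives the trans α-alkyl β-silyloxy ketone, the thermodynamically preferred epimer, without β-elimination.

**Step 9**
Reactants: 12 pentane-2,4-dione; 13 1-bromobut-2-yne
Product: 15 hept-5-yn-2-one, via alkylated diketone 14 (not isolated)
Conditions: K2CO3, EtOH, reflux
Reagents that add atoms: none
Why: C-alkylation of the diketone followed in the same pot by retro-Claisen loss of one acetyl group to ethanol (alkylation–cleavage) gives the methyl ketone directly.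

**Step 10**
Reactants: 15 hept-5-yn-2-one
Product: 16 N′-(hept-5-yn-2-ylidene)-2,4,6-triisopropylbenzenesulfonohydrazide
Conditions: 2,4,6-triisopropylbenzenesulfonohydrazide, MeOH, HCl (cat.), rt
Reagents that add atoms: 2,4,6-triisopropylbenzenesulfonohydrazide, CC(C)c1cc(C(C)C)c(S(=O)(=O)NN)c(C(C)C)c1
Why: Hydrazone condensation gives the Shapiro precursor with the sulfonamide syn to the methyl group.

**Step 11**
Reactants: 16 the trisylhydrazone; 11 (2R,3S)-3-(tert-butyldimethylsilyloxy)-2-[3-(tert-butyldimethylsilyloxy)propyl]cyclopentan-1-one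
Product: 19 (1S,2R,3S)-3-(tert-butyldimethylsilyloxy)-2-[3-(tert-butyldimethylsilyloxy)propyl]-1-(hepta-1-en-5-yn-2-yl)cyclopentan-1-ol, via vinyllithium 17 (not isolated), via organocerium 18 (not isolated)
Conditions: 16, n-BuLi (2.1 equiv), THF, −78 to 0 °C; CeCl3, −78 °C; then 11, −78 °C
Reagents that add atoms: none
Why: Shapiro reaction (dianion at the methyl group, loss of sulfinate and N2) gives the 2-lithio-1-alkene, whose non-basic cerium derivative should add to the enolisable ketone from the face anti to the adjacent arm.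

**Step 12**
Reactants: 19 the tertiary allylic alcohol
Product: 20 (1S,2R,3S)-3-(tert-butyldimethylsilyloxy)-2-[3-(tert-butyldimethylsilyloxy)propyl]-1-[(2R)-2-(pent-3-yn-1-yl)oxiran-2-yl]cyclopentan-1-ol
Conditions: VO(acac)2 (cat.), t-BuOOH, CH2Cl2, 0 °C to rt
Reagents that add atoms: tert-butyl hydroperoxide, CC(C)(C)OO
Why: Hydroxyl-directed epoxidation through the vanadate ester, in a transition state that keeps the ring CH2 next to the alkene substituent and the arm-bearing carbon away from it, should give the (R)-oxirane centre; the alkyne is not touched.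

**Step 13**
Reactants: 20 the epoxy cyclopentanol
Product: 21 (2S,3S,4S)-4-(tert-butyldimethylsilyloxy)-3-[3-(tert-butyldimethylsilyloxy)propyl]-2-(hydroxymethyl)-2-(pent-3-yn-1-yl)cyclohexan-1-one
Conditions: ZnBr2, CH2Cl2, 0 °C to rt
Reagents that add atoms: none
Why: ZnBr2 binds the tertiary hydroxyl and the oxirane oxygen of 20, the fully substituted oxirane C–O bond ionises, and the cyclopentane bond from the carbinol carbon to the arm-bearing carbon shifts to that centre while the carbinol becomes the ketone, which forms the C2–C3 bond of ring A. The closest known reaction type is the Lewis-acid semipinacol rearrangement of 2,3-epoxy alcohols, here a 1-oxiranylcyclopentanol going to a 2-(hydroxymethyl)cyclohexanone. Ring A is closed by one-carbon ring expansion through a 1,2-alkyl shift, not by a cyclisation. The quaternary C2 forms with inversion at the oxirane carbon, so its configuration (2S) is dictated by the (R)-epoxide centre from step 12, while the migrating carbon keeps its configuration and becomes C3 (3S). The step needs migration of the methine carbon and not of the ring CH2: in the zinc chelate of this epoxide diastereomer the methine carbon is antiperiplanar to the breaking C–O bond and is also the more substituted, better migrating group. The oxirane CH2–O bond stays intact and ends as the hydroxymethyl group.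

**Step 14**
Reactants: 21 the hydroxymethyl cyclohexanone
Product: 22 [(1R,2S,3S)-3-(tert-butyldimethylsilyloxy)-2-[3-(tert-butyldimethylsilyloxy)propyl]-6-methylidene-1-(pent-3-yn-1-yl)cyclohexyl]methanol
Conditions: Zn, CH2Br2, TiCl4, THF/CH2Cl2, 0 °C to rt
Reagents that add atoms: dibromomethane, BrCBr
Why: Takai–Lombardo methylenation uses a non-basic gem-dimetallic reagent, so the hindered β-hydroxy ketone is methylenated without retro-aldol loss of the hydroxymethyl group.

**Step 15**
Reactants: 22 the homoallylic alcohol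
Product: 23 [(3S,4S,5S,6S)-6-(tert-butyldimethylsilyloxy)-5-[3-(tert-butyldimethylsilyloxy)propyl]-4-(pent-3-yn-1-yl)-1-oxaspiro[2.5]octan-4-yl]methanol
Conditions: VO(acac)2 (cat.), t-BuOOH, toluene, rt
Reagents that add atoms: tert-butyl hydroperoxide, CC(C)(C)OO
Why: Homoallylic-hydroxyl-directed epoxidation delivers oxygen to the methylene face syn to the CH2OH group, which places the C1 oxygen cis to the future C2 methyl.

**Step 16**
Reactants: 23 the spiro epoxy alcohol
Product: 24 [(3S,4S,5S,6S)-6-(tert-butyldimethylsilyloxy)-5-[3-(tert-butyldimethylsilyloxy)propyl]-4-(pent-3-yn-1-yl)-1-oxaspiro[2.5]octan-4-yl]methyl methanesulfonate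
Conditions: MeSO2Cl, Et3N, CH2Cl2, 0 °C
Reagents that add atoms: methanesulfonyl chloride, CS(=O)(=O)Cl
Why: Sulfonylation of the primary neopentyl alcohol prepares it for hydride displacement.

**Step 17**
Reactants: 24 the epoxy mesylate
Product: 26 (1S,2S,3S,4S)-4-(tert-butyldimethylsilyloxy)-3-[3-(tert-butyldimethylsilyloxy)propyl]-1,2-dimethyl-2-(pent-3-yn-1-yl)cyclohexan-1-ol, via hydroxy mesylate 25 (not isolated)
Conditions: LiEt3BH (excess), THF, 0 °C to reflux
Reagents that add atoms: none
Why: LiEt3BH opens the 1,1-disubstituted epoxide at its CH2 to give the tertiary carbinol with the C1 methyl and then displaces the neopentyl mesylate by hydride (directly or through the oxetane formed by the neighbouring alkoxide, both paths giving the C2 methyl); an ionic reduction is chosen because a primary radical here would cyclise onto the alkyne.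

**Step 18**
Reactants: 26 the alkynyl tertiary alcohol
Product: 28 (1S,2S,3S,4S)-4-(tert-butyldimethylsilyloxy)-3-[3-(tert-butyldimethylsilyloxy)propyl]-2-[(E)-4-iodopent-3-en-1-yl]-1,2-dimethylcyclohexan-1-ol, via alkenylzirconocene 27 (not isolated)
Conditions: Cp2Zr(H)Cl (3 equiv), THF, rt to 45 °C; then I2, 0 °C
Reagents that add atoms: iodine, II
Why: Hydrozirconation adds Zr–H syn and, after equilibration with excess reagent, places zirconium on the less hindered methyl-bearing carbon; iodinolysis with retention gives the (E)-2-iodoalkene.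

**Step 19**
Reactants: 28 the bis-silyl vinyl iodide
Product: 29 (1S,2S,3S,4S)-3-(3-hydroxypropyl)-2-[(E)-4-iodopent-3-en-1-yl]-1,2-dimethylcyclohexane-1,4-diol
Conditions: Bu4NF, THF, rt to 40 °C
Reagents that add atoms: none
Why: Fluoride cleaves both silyl ethers; the vinyl iodide and the tertiary alcohol are inert.

**Step 20**
Reactants: 29 the triol; 30 2-(diethoxyphosphoryl)propanoic acid
Product: 31 3-[(1S,2S,3S,6S)-3,6-dihydroxy-2-[(E)-4-iodopent-3-en-1-yl]-2,3-dimethylcyclohexyl]propyl 2-(diethoxyphosphoryl)propanoate (both epimers at the phosphonate carbon)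
Conditions: 30 (1.05 equiv), EDC·HCl, DMAP (cat.), CH2Cl2, 0 °C
Reagents that add atoms: none
Why: Carbodiimide (Steglich) esterification should take place at the unhindered primary hydroxyl far faster than at the flanked secondary or the tertiary one when the acid is limiting.

**Step 21**
Reactants: 31 the hydroxy phosphonate ester
Product: 32 3-[(1S,2S,3S)-3-hydroxy-2-[(E)-4-iodopent-3-en-1-yl]-2,3-dimethyl-6-oxocyclohexyl]propyl 2-(diethoxyphosphoryl)propanoate
Conditions: Dess–Martin periodinane, NaHCO3, CH2Cl2, rt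
Reagents that add atoms: none
Why: Dess–Martin oxidation of the only secondary alcohol gives the C4 ketone; the arm oxygen is already acylated, so no lactol can form.

**Step 22**
Reactants: 32 the keto phosphonate
Product: 33 eight-membered α-methyl enoate lactone fused to ring A at C3–C4 (carbonyl carbon syn to C3), carrying the (E)-4-iodopent-3-enyl chain; ring A stereocentres as in 32
Conditions: LiCl, DBU, MeCN (high dilution), rt to 50 °C
Reagents that add atoms: none
Why: Proposed new method: the lithium-chelated phosphonate carbanion should add to the C4 ketone through the ester tether and the oxaphosphetane collapse to the tetrasubstituted alkene, the tether allowing only the isomer with the carbonyl carbon syn to C3 because a trans double bond is too strained in an eight-membered ring; the closest known reaction type is the intramolecular Horner–Wadsworth–Emmons lactonisation of keto phosphonoacetates under Masamune–Roush conditions, established for five- and six-membered and for macrocyclic enoate lactones but not for an eight-membered ring closing onto a ketone.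

**Step 23**
Reactants: 34 hex-1-en-5-yne
Product: 37 (E)-4-methylocta-3,7-dien-1-ol, via alkenylalane 35 (not isolated), via lithium alkenylaluminate 36 (not isolated)
Conditions: Me3Al, Cp2ZrCl2 (cat.), CH2Cl2, rt; n-BuLi, hexane/THF, −78 °C; oxirane, −78 to 0 °C
Reagents that add atoms: trimethylaluminium, C[Al](C)C; oxirane, C1CO1
Why: Negishi zirconium-catalysed methylalumination adds Me and Al syn to the alkyne (methyl on the internal carbon), and the derived aluminate opens oxirane with retention to give the (E)-homoallylic alcohol; the terminal alkene does not react.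

**Step 24**
Reactants: 37 (E)-4-methylocta-3,7-dien-1-ol
Product: 38 2-[(2R,3R)-3-(but-3-en-1-yl)-3-methyloxiran-2-yl]ethan-1-ol
Conditions: D-fructose-derived Shi ketone (0.3 equiv), Oxone (2KHSO5·KHSO4·K2SO4), K2CO3, Bu4NHSO4 (cat.), Na2B4O7 buffer, MeCN/CH2(OMe)2/H2O, 0 °C
Reagents that add atoms: potassium peroxymonosulfate, [K+].[O-]S(=O)(=O)OO
Why: Shi epoxidation: the chiral dioxirane should attack only the electron-rich trisubstituted alkene through the spiro transition state and give the (R,R)-epoxide, while the monosubstituted alkene is left alone.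

**Step 25**
Reactants: 38 the vinyl-terminated epoxy alcohol
Product: 39 2-[(2R,3R)-3-methyl-3-(4-methylpent-3-en-1-yl)oxiran-2-yl]ethan-1-ol
Conditions: 2-methylbut-2-ene (excess), second-generation Grubbs catalyst RuCl2(=CHPh)(H2IMes)(PCy3) (cat.), CH2Cl2, 40 °C
Reagents that add atoms: 2-methylbut-2-ene, CC=C(C)C
Why: Cross-metathesis of the terminal alkene with 2-methylbut-2-ene installs the prenyl terminus with loss of propene; the trisubstituted epoxide and the free alcohol are tolerated.

**Step 26**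
Reactants: 39 the epoxy alcohol
Product: 40 2-[(2R,3R)-3-methyl-3-(4-methylpent-3-en-1-yl)oxiran-2-yl]acetaldehyde
Conditions: Dess–Martin periodinane, NaHCO3, CH2Cl2, 0 °C; used crude at once
Reagents that add atoms: none
Why: Buffered Dess–Martin oxidation gives the β,γ-epoxy aldehyde under neutral conditions that avoid both acid-induced cyclisation and base-induced epoxide opening.

**Step 27**
Reactants: 33 the iodo lactone; 40 the epoxy aldehyde
Product: 41 lactone 33 in which iodine is replaced by the (1R)-1-hydroxy-2-[(2R,3R)-3-methyl-3-(4-methylpent-3-en-1-yl)oxiran-2-yl]ethyl group (E alkene retained)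
Conditions: CrCl2, NiCl2 (cat.), chiral oxazoline–sulfonamide ligand (Kishi type), Et3N, THF, rt
Reagents that add atoms: none
Why: Nozaki–Hiyama–Kishi coupling: nickel activates the C–I bond, the alkenyl group passes to chromium with retention of geometry and adds only to the aldehyde, the chiral trivalent chromium complex setting C5′ (R) in the sense that matches the usual 1,3-anti preference of β-oxygenated aldehydes.

**Step 28**
Reactants: 41 the hydroxy epoxide
Product: 42 lactone 33 in which iodine is replaced by the (2R,4R,5S)-4-hydroxy-5-methyl-5-(4-methylpent-3-en-1-yl)oxolan-2-yl group (ring B closed)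
Conditions: camphor-10-sulfonic acid (cat.), CH2Cl2, 0 °C
Reagents that add atoms: none
Why: Acid-catalysed 5-endo epoxy-alcohol cyclisation: the C5′ hydroxyl attacks the tertiary epoxide carbon with inversion (giving 2′S) while the C3′–O bond is kept (3′R), and the strained 4-exo alternative does not compete.

**Step 29**
Reactants: 42 the tetrahydrofuran lactone
Product: 43 (1S,2S,3R,4Z)-2-{(3E)-4-[(2R,4R,5S)-4-hydroxy-5-methyl-5-(4-methylpent-3-en-1-yl)oxolan-2-yl]pent-3-en-1-yl}-4-(1-hydroxypropan-2-ylidene)-3-(3-hydroxypropyl)-1,2-dimethylcyclohexan-1-ol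
Conditions: i-Bu2AlH (excess), CH2Cl2, −78 to −20 °C; aqueous KNaC4H4O6 work-up
Reagents that add atoms: none
Why: Hydride reduction of the enoate lactone through the lactol gives the allylic alcohol and frees the arm hydroxyl without touching the alkene geometry.

**Step 30**
Reactants: 43 the allylic alcohol
Product: 44 target CNP0155390.1, (2Z)-2-[(2R,3S,4S)-4-hydroxy-2-(3-hydroxypropyl)-3-{(3E)-4-[(2R,4R,5S)-4-hydroxy-5-methyl-5-(4-methylpent-3-en-1-yl)oxolan-2-yl]pent-3-en-1-yl}-3,4-dimethylcyclohexylidene]propanal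
Conditions: MnO2 (activated, excess), CH2Cl2, rt
Reagents that add atoms: none
Why: MnO2 oxidises only the allylic primary alcohol, so the enal should form in the presence of the saturated primary, secondary and tertiary hydroxyls.

**Compound list**
1 | cyclopent-2-en-1-one | O=C1C=CCC1 | starting material
2 | 2-iodocyclopent-2-en-1-one | O=C1CCC=C1I | intermediate
3 | (S)-2-iodocyclopent-2-en-1-ol | O[C@H]1CCC=C1I | intermediate
4 | (S)-1-iodo-5-(4-methoxybenzyloxy)cyclopent-1-ene | COc1ccc(CO[C@H]2CCC=C2I)cc1 | intermediate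
5 | allyloxy(tert-butyl)dimethylsilane | C=CCO[Si](C)(C)C(C)(C)C | starting material
6 | 9-[3-(tert-butyldimethylsilyloxy)propyl]-9-borabicyclo[3.3.1]nonane | CC(C)(C)[Si](C)(C)OCCCB1C2CCCC1CCC2 | intermediate
7 | tert-butyl{3-[(5S)-5-(4-methoxybenzyloxy)cyclopent-1-en-1-yl]propoxy}dimethylsilane | COc1ccc(CO[C@H]2CCC=C2CCCO[Si](C)(C)C(C)(C)C)cc1 | intermediate
8 | (1S,2R,3S)-2-[3-(tert-butyldimethylsilyloxy)propyl]-3-(4-methoxybenzyloxy)cyclopentan-1-ol | COc1ccc(CO[C@H]2CC[C@H](O)[C@H]2CCCO[Si](C)(C)C(C)(C)C)cc1 | intermediate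
9 | 1-{[(1S,2S,3S)-3-(tert-butyldimethylsilyloxy)-2-[3-(tert-butyldimethylsilyloxy)propyl]cyclopentyl]oxymethyl}-4-methoxybenzene | COc1ccc(CO[C@H]2CC[C@H](O[Si](C)(C)C(C)(C)C)[C@H]2CCCO[Si](C)(C)C(C)(C)C)cc1 | intermediate
10 | (1S,2S,3S)-3-(tert-butyldimethylsilyloxy)-2-[3-(tert-butyldimethylsilyloxy)propyl]cyclopentan-1-ol | O[C@H]1CC[C@H](O[Si](C)(C)C(C)(C)C)[C@H]1CCCO[Si](C)(C)C(C)(C)C | intermediate
11 | (2R,3S)-3-(tert-butyldimethylsilyloxy)-2-[3-(tert-butyldimethylsilyloxy)propyl]cyclopentan-1-one | O=C1CC[C@H](O[Si](C)(C)C(C)(C)C)[C@H]1CCCO[Si](C)(C)C(C)(C)C | intermediate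
12 | pentane-2,4-dione | CC(=O)CC(C)=O | starting material
13 | 1-bromobut-2-yne | CC#CCBr | starting material
14 | 3-(but-2-yn-1-yl)pentane-2,4-dione | CC#CCC(C(C)=O)C(C)=O | intermediate
15 | hept-5-yn-2-one | CC#CCCC(C)=O | intermediate
16 | N′-[(E)-hept-5-yn-2-ylidene]-2,4,6-triisopropylbenzenesulfonohydrazide | CC#CCC/C(C)=N/NS(=O)(=O)c1c(C(C)C)cc(C(C)C)cc1C(C)C | intermediate
17 | 2-lithiohepta-1-en-5-yne | [Li]C(=C)CCC#CC | intermediate
18 | dichloro(hepta-1-en-5-yn-2-yl)cerium | C=C(CCC#CC)[Ce](Cl)Cl | intermediate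
19 | (1S,2R,3S)-3-(tert-butyldimethylsilyloxy)-2-[3-(tert-butyldimethylsilyloxy)propyl]-1-(hepta-1-en-5-yn-2-yl)cyclopentan-1-ol | O[C@@]1(C(=C)CCC#CC)CC[C@H](O[Si](C)(C)C(C)(C)C)[C@H]1CCCO[Si](C)(C)C(C)(C)C | intermediate
20 | (1S,2R,3S)-3-(tert-butyldimethylsilyloxy)-2-[3-(tert-butyldimethylsilyloxy)propyl]-1-[(2R)-2-(pent-3-yn-1-yl)oxiran-2-yl]cyclopentan-1-ol | O[C@@]1([C@@]2(CCC#CC)CO2)CC[C@H](O[Si](C)(C)C(C)(C)C)[C@H]1CCCO[Si](C)(C)C(C)(C)C | intermediate
21 | (2S,3S,4S)-4-(tert-butyldimethylsilyloxy)-3-[3-(tert-butyldimethylsilyloxy)propyl]-2-(hydroxymethyl)-2-(pent-3-yn-1-yl)cyclohexan-1-one | CC#CCC[C@@]1(CO)[C@H](CCCO[Si](C)(C)C(C)(C)C)[C@@H](O[Si](C)(C)C(C)(C)C)CCC1=O | intermediate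
22 | [(1R,2S,3S)-3-(tert-butyldimethylsilyloxy)-2-[3-(tert-butyldimethylsilyloxy)propyl]-6-methylidene-1-(pent-3-yn-1-yl)cyclohexyl]methanol | CC#CCC[C@@]1(CO)[C@H](CCCO[Si](C)(C)C(C)(C)C)[C@@H](O[Si](C)(C)C(C)(C)C)CCC1=C | intermediate
23 | [(3S,4S,5S,6S)-6-(tert-butyldimethylsilyloxy)-5-[3-(tert-butyldimethylsilyloxy)propyl]-4-(pent-3-yn-1-yl)-1-oxaspiro[2.5]octan-4-yl]methanol | CC#CCC[C@@]1(CO)[C@H](CCCO[Si](C)(C)C(C)(C)C)[C@@H](O[Si](C)(C)C(C)(C)C)CC[C@@]12CO2 | intermediate
24 | [(3S,4S,5S,6S)-6-(tert-butyldimethylsilyloxy)-5-[3-(tert-butyldimethylsilyloxy)propyl]-4-(pent-3-yn-1-yl)-1-oxaspiro[2.5]octan-4-yl]methyl methanesulfonate | CC#CCC[C@@]1(COS(C)(=O)=O)[C@H](CCCO[Si](C)(C)C(C)(C)C)[C@@H](O[Si](C)(C)C(C)(C)C)CC[C@@]12CO2 | intermediate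
25 | [(1S,2S,3S,6S)-3-(tert-butyldimethylsilyloxy)-2-[3-(tert-butyldimethylsilyloxy)propyl]-6-hydroxy-6-methyl-1-(pent-3-yn-1-yl)cyclohexyl]methyl methanesulfonate | CC#CCC[C@@]1(COS(C)(=O)=O)[C@H](CCCO[Si](C)(C)C(C)(C)C)[C@@H](O[Si](C)(C)C(C)(C)C)CC[C@]1(C)O | intermediate
26 | (1S,2S,3S,4S)-4-(tert-butyldimethylsilyloxy)-3-[3-(tert-butyldimethylsilyloxy)propyl]-1,2-dimethyl-2-(pent-3-yn-1-yl)cyclohexan-1-ol | CC#CCC[C@@]1(C)[C@H](CCCO[Si](C)(C)C(C)(C)C)[C@@H](O[Si](C)(C)C(C)(C)C)CC[C@]1(C)O | intermediate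
27 | (E)-alkenyl(chloro)zirconocene of 26, zirconium on the methyl-bearing alkene carbon, tertiary oxygen as its chlorozirconocene alkoxide | C/C(=C\CC[C@@]1(C)[C@H](CCCO[Si](C)(C)C(C)(C)C)[C@@H](O[Si](C)(C)C(C)(C)C)CC[C@]1(C)O[Zr](Cl)(C1C=CC=C1)C1C=CC=C1)[Zr](Cl)(C1C=CC=C1)C1C=CC=C1 | intermediate
28 | (1S,2S,3S,4S)-4-(tert-butyldimethylsilyloxy)-3-[3-(tert-butyldimethylsilyloxy)propyl]-2-[(E)-4-iodopent-3-en-1-yl]-1,2-dimethylcyclohexan-1-ol | C/C(I)=C\CC[C@@]1(C)[C@H](CCCO[Si](C)(C)C(C)(C)C)[C@@H](O[Si](C)(C)C(C)(C)C)CC[C@]1(C)O | intermediate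
29 | (1S,2S,3S,4S)-3-(3-hydroxypropyl)-2-[(E)-4-iodopent-3-en-1-yl]-1,2-dimethylcyclohexane-1,4-diol | C/C(I)=C\CC[C@@]1(C)[C@H](CCCO)[C@@H](O)CC[C@]1(C)O | intermediate
30 | 2-(diethoxyphosphoryl)propanoic acid | CCOP(=O)(OCC)C(C)C(=O)O | starting material
31 | 3-[(1S,2S,3S,6S)-3,6-dihydroxy-2-[(E)-4-iodopent-3-en-1-yl]-2,3-dimethylcyclohexyl]propyl 2-(diethoxyphosphoryl)propanoate | C/C(I)=C\CC[C@@]1(C)[C@H](CCCOC(=O)C(C)P(=O)(OCC)OCC)[C@@H](O)CC[C@]1(C)O | intermediate
32 | 3-[(1S,2S,3S)-3-hydroxy-2-[(E)-4-iodopent-3-en-1-yl]-2,3-dimethyl-6-oxocyclohexyl]propyl 2-(diethoxyphosphoryl)propanoate | C/C(I)=C\CC[C@@]1(C)[C@H](CCCOC(=O)C(C)P(=O)(OCC)OCC)C(=O)CC[C@]1(C)O | intermediate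
33 | eight-membered α-methyl enoate lactone fused to ring A at C3–C4 (carbonyl carbon syn to C3), with C1 hydroxyl, C1 and C2 methyls and the (E)-4-iodopent-3-enyl chain on C2 | C/C(I)=C\CC[C@@]1(C)[C@@H]2CCCOC(=O)/C(C)=C2/CC[C@]1(C)O | intermediate
34 | hex-1-en-5-yne | C=CCCC#C | starting material
35 | dimethyl[(E)-2-methylhexa-1,5-dien-1-yl]alane | C=CCC/C(C)=C/[Al](C)C | intermediate
36 | lithium butyl(dimethyl)[(E)-2-methylhexa-1,5-dien-1-yl]aluminate | [Li+].C=CCC/C(C)=C/[Al-](C)(C)CCCC | intermediate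
37 | (E)-4-methylocta-3,7-dien-1-ol | OCC/C=C(\C)CCC=C | intermediate
38 | 2-[(2R,3R)-3-(but-3-en-1-yl)-3-methyloxiran-2-yl]ethan-1-ol | OCC[C@H]1O[C@]1(C)CCC=C | intermediate
39 | 2-[(2R,3R)-3-methyl-3-(4-methylpent-3-en-1-yl)oxiran-2-yl]ethan-1-ol | OCC[C@H]1O[C@]1(C)CCC=C(C)C | intermediate
40 | 2-[(2R,3R)-3-methyl-3-(4-methylpent-3-en-1-yl)oxiran-2-yl]acetaldehyde | O=CC[C@H]1O[C@]1(C)CCC=C(C)C | intermediate
41 | lactone 33 with iodine replaced by the (1R)-1-hydroxy-2-[(2R,3R)-3-methyl-3-(4-methylpent-3-en-1-yl)oxiran-2-yl]ethyl group | CC(C)=CCC[C@@]1(C)O[C@@H]1C[C@@H](O)/C(C)=C/CC[C@@]2(C)[C@@H]3CCCOC(=O)/C(C)=C3/CC[C@]2(C)O | intermediate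
42 | lactone 33 with iodine replaced by the (2R,4R,5S)-4-hydroxy-5-methyl-5-(4-methylpent-3-en-1-yl)oxolan-2-yl group | CC(C)=CCC[C@]1(C)O[C@@H](/C(C)=C/CC[C@@]2(C)[C@@H]3CCCOC(=O)/C(C)=C3/CC[C@]2(C)O)C[C@H]1O | intermediate
43 | (1S,2S,3R,4Z)-2-{(3E)-4-[(2R,4R,5S)-4-hydroxy-5-methyl-5-(4-methylpent-3-en-1-yl)oxolan-2-yl]pent-3-en-1-yl}-4-(1-hydroxypropan-2-ylidene)-3-(3-hydroxypropyl)-1,2-dimethylcyclohexan-1-ol | CC(C)=CCC[C@]1(C)O[C@@H](/C(C)=C/CC[C@@]2(C)[C@H](CCCO)/C(=C(/C)CO)CC[C@]2(C)O)C[C@H]1O | intermediate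
44 | CNP0155390.1, (2Z)-2-[(2R,3S,4S)-4-hydroxy-2-(3-hydroxypropyl)-3-{(3E)-4-[(2R,4R,5S)-4-hydroxy-5-methyl-5-(4-methylpent-3-en-1-yl)oxolan-2-yl]pent-3-en-1-yl}-3,4-dimethylcyclohexylidene]propanal | CC(C)=CCC[C@]1(C)O[C@@H](/C(C)=C/CC[C@@]2(C)[C@H](CCCO)/C(=C(/C)C=O)CC[C@]2(C)O)C[C@H]1O | target

**Step count and risks**
Total steps: 30. Longest linear sequence: 24 (steps 1–8, 11–22, 27–30).

Steps most likely to fail:

1. Step 22 (bears the label "Proposed new method:"). The eight-membered ring closure onto a hindered ketone may be too slow, so that oligomers form or the base epimerises C3 next to the ketone before the olefination takes place. The fallback uses known chemistry, sets out from triol 29 and comes back at diol 43. The primary hydroxyl of 29 is silylated (t-BuMe2SiCl, imidazole) to the mono silyl ether F1, and Dess–Martin oxidation gives the C4 ketone F2. CH2=C(CH3)MgBr with CeCl3 adds to give the tertiary isopropenyl carbinol F3. Pyridinium chlorochromate C5H5NH[CrO3Cl] then brings about the Babler–Dauben oxidative 1,3-transposition to the enal F4; the chair [3,3] shift of the chromate ester should turn the methyl group toward the less hindered C5 and so place the formyl group syn to C3, and the other geometric isomer is removed by chromatography. NaBH4/CeCl3 reduces F4 to the allylic alcohol F5, and Bu4NF removes the silyl group to give the iodo triol F6. Ni/Cr coupling of F6 with aldehyde 40 under the conditions of step 27 gives the epoxy tetraol F7, and camphor-10-sulfonic acid closes ring B to give 43, which is oxidised as in step 30.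

2. Step 13. The ring CH2 may migrate in place of the methine carbon, or the epoxide may open without any shift (to a bromohydrin or an allylic diol), and a silyl ether may be lost to the Lewis acid. The fallback sets out from epoxy alcohol 20 and comes back at ketone 21. The tertiary hydroxyl is silylated (Me3SiOSO2CF3, 2,6-lutidine) to the epoxy silyl ether F8, which is rearranged with TiCl4 in CH2Cl2 at −78 °C (Suzuki–Tsuchihashi variant of the same 1,2-shift). There the silyloxy group drives the anti migration at low temperature without a zinc chelate, and aqueous work-up frees 21.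

3. Step 27. Facial selectivity at C5′ may be poor, made worse if the β,γ-epoxy aldehyde is partly lost by epoxide opening before it couples. The fallback sets out from iodide 33 and aldehyde 40 and comes back at 41. Coupling with CrCl2 and NiCl2 (cat.) in DMSO without a chiral ligand gives 41 together with its C5′ epimer F9. The mixture is oxidised at once (Dess–Martin periodinane, NaHCO3), before the epoxy alcohol can cyclise, to the enone F10. Reduction with (S)-2-methyl-CBS-oxazaborolidine and catecholborane at −78 °C returns the (R)-carbinol 41 under reagent control, the alkenyl side acting as the large group.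

**Further compounds**
F1 | step 22 | (1S,2S,3S,4S)-3-[3-(tert-butyldimethylsilyloxy)propyl]-2-[(E)-4-iodopent-3-en-1-yl]-1,2-dimethylcyclohexane-1,4-diol | C/C(I)=C\CC[C@@]1(C)[C@H](CCCO[Si](C)(C)C(C)(C)C)[C@@H](O)CC[C@]1(C)O
F2 | step 22 | (2S,3S,4S)-2-[3-(tert-butyldimethylsilyloxy)propyl]-4-hydroxy-3-[(E)-4-iodopent-3-en-1-yl]-3,4-dimethylcyclohexan-1-one | C/C(I)=C\CC[C@@]1(C)[C@H](CCCO[Si](C)(C)C(C)(C)C)C(=O)CC[C@]1(C)O
F3 | step 22 | isopropenyl carbinol from F2 (C4 bearing OH and prop-1-en-2-yl, configuration at C4 not defined) | C/C(I)=C\CC[C@@]1(C)[C@H](CCCO[Si](C)(C)C(C)(C)C)C(O)(C(C)=C)CC[C@]1(C)O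
F4 | step 22 | (2Z)-2-[(2R,3S,4S)-2-[3-(tert-butyldimethylsilyloxy)propyl]-4-hydroxy-3-[(E)-4-iodopent-3-en-1-yl]-3,4-dimethylcyclohexylidene]propanal | C/C(I)=C\CC[C@@]1(C)[C@H](CCCO[Si](C)(C)C(C)(C)C)/C(=C(/C)C=O)CC[C@]1(C)O
F5 | step 22 | allylic alcohol from F4 (formyl group reduced to CH2OH, silyl ether kept) | C/C(I)=C\CC[C@@]1(C)[C@H](CCCO[Si](C)(C)C(C)(C)C)/C(=C(/C)CO)CC[C@]1(C)O
F6 | step 22 | (1S,2S,3R,4Z)-4-(1-hydroxypropan-2-ylidene)-3-(3-hydroxypropyl)-2-[(E)-4-iodopent-3-en-1-yl]-1,2-dimethylcyclohexan-1-ol | C/C(I)=C\CC[C@@]1(C)[C@H](CCCO)/C(=C(/C)CO)CC[C@]1(C)O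
F7 | step 22 | F6 with iodine replaced by the (1R)-1-hydroxy-2-[(2R,3R)-3-methyl-3-(4-methylpent-3-en-1-yl)oxiran-2-yl]ethyl group | CC(C)=CCC[C@@]1(C)O[C@@H]1C[C@@H](O)/C(C)=C/CC[C@@]2(C)[C@H](CCCO)/C(=C(/C)CO)CC[C@]2(C)O
F8 | step 13 | trimethylsilyl ether of 20 at the tertiary hydroxyl | C[Si](C)(C)O[C@@]1([C@@]2(CCC#CC)CO2)CC[C@H](O[Si](C)(C)C(C)(C)C)[C@H]1CCCO[Si](C)(C)C(C)(C)C
F9 | step 27 | C5′ epimer of 41 ((1S)-1-hydroxy at the carbinol carbon) | CC(C)=CCC[C@@]1(C)O[C@@H]1C[C@H](O)/C(C)=C/CC[C@@]2(C)[C@@H]3CCCOC(=O)/C(C)=C3/CC[C@]2(C)O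
F10 | step 27 | enone from 41 and F9 (C5′ ketone, epoxide intact) | CC(C)=CCC[C@@]1(C)O[C@@H]1CC(=O)/C(C)=C/CC[C@@]2(C)[C@@H]3CCCOC(=O)/C(C)=C3/CC[C@]2(C)O
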